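## Retrosynthetic overview

1. Cyclopentanone numbering: C1 is the carbonyl, C2 the CH bearing the cyclopropane, C3 the quaternary C(CH3) bearing the benzylic CH, and C4 and C5 the two CH2 groups. The strategy rests on the C1-C2-C3 array. C3 is beta to the carbonyl and sits between the enolisable C2 and the benzylic stereocentre, so cutting C1-C5 leaves a 2,3,3-trisubstituted pent-4-enal, which is a Claisen retron.
2. Endgame: the two formyl groups (Vilsmeier-Haack), the phenols (benzyl ethers) and the side-chain ketone (dioxolane) are unveiled last. C1-C5 is made by rhodium-catalysed hydroacylation of the C4=C5 vinyl group.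
3. Key disconnection: C2-C3, by a [3,3] shift of an allyl vinyl ether. That ether is assembled by copper-catalysed C-O coupling of E-vinyl iodide 6 with E-allylic alcohol 19.
4. Compound 6 comes from (+)-2-carene: ozonolysis of the ring C=C gives the cis-cyclopropane with its 3-oxobutyl arm and a formyl stub, and Takai olefination follows. Compound 19 comes from 2,4,6-trihydroxybenzaldehyde, isobutylmagnesium bromide and but-2-yn-1-ol, through an enantioselective alkenylboronate addition to an o-quinone methide.
5. Ring order: the arene is bought, the cyclopropane is inherited from carene (whose six-membered ring is opened), and the cyclopentanone is closed last.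

Key step: step 13

Assumption: the sense of induction of 3,3'-dibromo-BINOL cannot be carried over safely to an alkyl-substituted quinone methide. The route is therefore written for the catalyst antipode that gives the R benzylic carbon, to be identified in a pilot run; both antipodes are sold.

## Route

Step 1
Reactants: 1 (+)-2-carene, (1S,6R)-3,7,7-trimethylbicyclo[4.1.0]hept-2-ene
Product: 3 (1S,3R)-2,2-dimethyl-3-(3-oxobutyl)cyclopropane-1-carbaldehyde (cis), via secondary ozonide 2 (not isolated)
Conditions: O3, CH2Cl2, -78 °C; then PPh3, -78 °C to rt; neutral work-up, used promptly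
Reagents that add atoms: ozone, [O-][O+]=O
Why: Criegee ozonolysis cleaves the only C=C of 1, turning the ring CH= into the formyl group and the C(CH3)= into the methyl ketone without touching the two cyclopropane stereocentres, and the neutral phosphine reduction of 2 avoids enolisation of the epimerisable cis aldehyde.

Step 2
Reactants: 3 keto aldehyde; 4 iodoform
Product: 5 4-{(1R,3R)-3-[(E)-2-iodoethenyl]-2,2-dimethylcyclopropyl}butan-2-one
Conditions: CrCl2 (6 equiv), CHI3 (2 equiv), THF-dioxane 1:6, 0 °C to rt
Reagents that add atoms: iodoform (compound 4), IC(I)I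
Why: In the Takai iodo-olefination the geminal dichromium species formed from CHI3 and divalent chromium adds to aldehydes far faster than to ketones and eliminates to the E-vinyl iodide, and the medium is non-basic, so the methyl ketone and the cis ring configuration should survive.

Step 3
Reactants: 5 E-vinyl iodide ketone
Product: 6 2-(2-{(1R,3R)-3-[(E)-2-iodoethenyl]-2,2-dimethylcyclopropyl}ethyl)-2-methyl-1,3-dioxolane
Conditions: HOCH2CH2OH, pyridinium tosylate (cat.), benzene, Dean-Stark, 80 °C
Reagents that add atoms: ethylene glycol, OCCO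
Why: This is acid-catalysed ketalisation with azeotropic water removal, in which pyridinium tosylate is too weak an acid to open the vinylcyclopropane or affect the vinyl iodide and 80 °C lies well below the onset of any sigmatropic hydrogen shift.

Step 4
Reactants: 7 2,4,6-trihydroxybenzaldehyde
Product: 8 2,4-bis(benzyloxy)-6-hydroxybenzaldehyde
Conditions: BnBr (2.05 equiv), K2CO3, DMF, 0 °C to rt
Reagents that add atoms: benzyl bromide, BrCc1ccccc1
Why: Williamson etherification under stoichiometric control alkylates the para OH and one of the two equivalent ortho OH groups, while the last ortho OH is held in a strong hydrogen bond to the formyl oxygen and is the least nucleophilic site.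

Step 5
Reactants: 8 dibenzyl ether aldehyde; 9 isobutylmagnesium bromide
Product: 10 rac-3,5-bis(benzyloxy)-2-(1-hydroxy-3-methylbutyl)phenol
Conditions: iBuMgBr (2.3 equiv), THF, -20 to 0 °C; buffered aq. NH4Cl quench; used without storage
Reagents that add atoms: isobutylmagnesium bromide (compound 9), CC(C)C[Mg]Br
Why: Grignard 1,2-addition follows deprotonation of the phenol by the first equivalent, the carbinol carbon is formed racemic (harmless, since it becomes planar in step 10), and the buffered quench protects the readily ionised benzylic alcohol.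

Step 6
Reactants: 11 but-2-yn-1-ol
Product: 12 (but-2-yn-1-yloxy)(tert-butyl)dimethylsilane
Conditions: TBSCl, imidazole, CH2Cl2, 0 °C to rt
Reagents that add atoms: tert-butyldimethylsilyl chloride, CC(C)(C)[Si](C)(C)Cl
Why: Imidazole-promoted silylation of the primary alcohol keeps the hydroxyl from quenching the copper boryl species and from binding to boron later.

Step 7
Reactants: 12 silyl ether
Product: 13 (Z)-tert-butyldimethyl{[3-(4,4,5,5-tetramethyl-1,3,2-dioxaborolan-2-yl)but-2-en-1-yl]oxy}silane (boron on the CH3-bearing carbon and cis to the vinyl H)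
Conditions: B2pin2 (1.1 equiv), CuCl (10 mol %), PCy3 (12 mol %), NaOtBu (15 mol %), MeOH (2 equiv), toluene, rt
Reagents that add atoms: bis(pinacolato)diboron, CC1(C)OB(OC1(C)C)B1OC(C)(C)C(C)(C)O1
Why: In this copper-catalysed formal hydroboration (syn borylcupration, then protonolysis of C-Cu by methanol with retention) the propargylic oxygen polarises the alkyne so that copper ends up next to CH2O and boron on the methyl-bearing carbon, which fixes boron cis to the vinyl hydrogen.

Step 8
Reactants: 13 pinacol boronate
Product: 14 (Z)-{4-[(tert-butyldimethylsilyl)oxy]but-2-en-2-yl}boronic acid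
Conditions: NaIO4 (3 equiv), NH4OAc (3 equiv), acetone-H2O 1:1, rt
Reagents that add atoms: water, O
Why: Pinacol esters do not transesterify directly with ethanol, so the diol is removed irreversibly by periodate glycol cleavage of the pinacol present in hydrolytic equilibrium, and the buffered medium leaves the silyl ether and the alkene geometry alone.

Step 9
Reactants: 14 boronic acid
Product: 15 diethyl (Z)-{4-[(tert-butyldimethylsilyl)oxy]but-2-en-2-yl}boronate
Conditions: EtOH (excess), 3 Å sieves, toluene, rt; filtered and concentrated under Ar, used at once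
Reagents that add atoms: ethanol, CCO
Why: Reversible boronic acid esterification, driven by molecular sieves, gives a labile acyclic ester that can exchange with a catalytic chiral diol in the next step.

Step 10
Reactants: 10 racemic o-hydroxybenzyl alcohol; 15 diethyl alkenylboronate (1.5 equiv)
Product: 17 3,5-bis(benzyloxy)-2-[(2E,4R)-1-(tert-butyldimethylsilyloxy)-3,6-dimethylhept-2-en-4-yl]phenol, via o-quinone methide 16 (not isolated)
Conditions: 3,3'-Br2-BINOL (15 mol %, antipode giving R), 4 Å sieves, toluene, 0 °C to rt
Reagents that add atoms: none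
Why: In this chiral-diol-catalysed 1,4-addition of an alkenylboronate to an o-quinone methide, boron-assisted loss of water from the electron-rich 10 gives 16, and the dibromo-BINOL replaces ethoxide on boron to give a more Lewis-acidic boronate that binds the quinone methide oxygen and delivers the alkenyl group to one face of the methide carbon in a closed transition state, which sets the R benzylic centre, rearomatises the ring and retains the alkene geometry.

Step 11
Reactants: 17 (R)-phenol
Product: 18 tert-butyl({(2E,4R)-3,6-dimethyl-4-[2,4,6-tris(benzyloxy)phenyl]hept-2-en-1-yl}oxy)dimethylsilane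
Conditions: BnBr, K2CO3, DMF, rt to 50 °C
Reagents that add atoms: benzyl bromide, BrCc1ccccc1
Why: Williamson etherification of the remaining phenol removes the acidic OH before the copper step, and the benzylic C-H is not acidic enough to be touched by carbonate.

Step 12
Reactants: 18 silyl ether
Product: 19 (2E,4R)-3,6-dimethyl-4-[2,4,6-tris(benzyloxy)phenyl]hept-2-en-1-ol
Conditions: Bu4NF, THF, 0 °C to rt
Reagents that add atoms: none
Why: Fluoride-induced desilylation, driven by the strong Si-F bond, frees the primary allylic alcohol without affecting the benzyl ethers, the alkene geometry or the stereocentre.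

Step 13
Reactants: 6 E-vinyl iodide dioxolane; 19 E-allylic alcohol
Product: 21 (2R,3R)-2-{(1R,3R)-2,2-dimethyl-3-[2-(2-methyl-1,3-dioxolan-2-yl)ethyl]cyclopropyl}-3-methyl-3-{(1R)-3-methyl-1-[2,4,6-tris(benzyloxy)phenyl]butyl}pent-4-enal, via allyl vinyl ether 20 (not isolated)
Conditions: CuI (10 mol %), 3,4,7,8-tetramethyl-1,10-phenanthroline (20 mol %), Cs2CO3 (1.5 equiv), o-xylene, 80 °C until 6 is consumed, then 110-120 °C (not higher)
Reagents that add atoms: none
Why: Phenanthroline-ligated monovalent copper joins the alkoxide of 19 to vinyl iodide 6 in an Ullmann-type C-O coupling with retention of the E geometry, and the resulting ether 20 then undergoes a concerted suprafacial [3,3] shift in the same flask that makes C2-C3 while O-CH2 breaks and unveils the C1 aldehyde and the C4=C5 vinyl group; no ring is closed in this step. The closest known reaction type is the domino copper-catalysed vinylation of allylic alcohols followed by Claisen rearrangement, which accepts gamma,gamma-disubstituted allylic alcohols and delivers quaternary carbons. In the chair the cyclopropyl group (E enol ether) and the benzylic arm (trans to CH2O) are equatorial and the C3 methyl is axial, so the E,E geometry translates into the (2R,3R) relationship, with cyclopropyl and benzylic arm trans on the later ring. The absolute sense at C3 is governed by the R benzylic carbon: with the aryl group anti to the forming bond, the benzylic H takes the outside position next to the geminal methyl (least 1,2-allylic strain and clear of the cyclopropyl group on C2) and isobutyl takes the inside position over the C4-H, so the enol ether reaches the face opposite the tris(benzyloxy)phenyl group, which is the face the target requires. The only selectivity that must be secured here is this facial selectivity at C3, because C2 can be equilibrated after step 14, and the 120 °C ceiling keeps the cis-alkyl vinylcyclopropane units of 6 and 20 below the onset of the homodienyl 1,5-hydrogen shift.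

Step 14
Reactants: 21 pentenal
Product: 22 (2R,3R)-2-{(1R,3R)-2,2-dimethyl-3-[2-(2-methyl-1,3-dioxolan-2-yl)ethyl]cyclopropyl}-3-methyl-3-{(1R)-3-methyl-1-[2,4,6-tris(benzyloxy)phenyl]butyl}cyclopentan-1-one
Conditions: [Rh(cod)2]BF4 (5 mol %), dppe (1,2-bis(diphenylphosphino)ethane, 5 mol %), CH2Cl2, brief H2 activation then Ar purge, then 21, rt to 40 °C; then DBU (0.3 equiv), toluene, rt, if the C2 epimer is present
Reagents that add atoms: none
Why: In this intramolecular alkene hydroacylation of a 4-pentenal, cationic monovalent rhodium inserts into the formyl C-H, the Rh-H adds to the vinyl group to place rhodium on terminal C5, and reductive elimination from the six-membered rhodacycle closes the five-membered ring at C1-C5, helped by the quaternary C3, which compresses the chain and blocks alkene migration, while DBU equilibrates C2 through the enolate to the more stable isomer with cyclopropyl trans to the benzylic arm, which is the target configuration.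

Step 15
Reactants: 22 tribenzyl ether cyclopentanone
Product: 23 (2R,3R)-2-{(1R,3R)-2,2-dimethyl-3-[2-(2-methyl-1,3-dioxolan-2-yl)ethyl]cyclopropyl}-3-methyl-3-[(1R)-3-methyl-1-(2,4,6-trihydroxyphenyl)butyl]cyclopentan-1-one
Conditions: H2 (1 atm), 10 % Pd/C, EtOAc-THF, rt; handled under Ar
Reagents that add atoms: none
Why: Hydrogenolysis of the aryl benzyl ethers on palladium at atmospheric pressure under neutral conditions leaves the unactivated alkyl cyclopropane, the ketone, the dioxolane and all stereocentres untouched.

Step 16
Reactants: 23 alkylphloroglucinol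
Product: 25 target 5-{(1R)-1-[(1R,2R)-2-{(1R,3R)-2,2-dimethyl-3-(3-oxobutyl)cyclopropyl}-1-methyl-3-oxocyclopentyl]-3-methylbutyl}-2,4,6-trihydroxybenzene-1,3-dicarbaldehyde, via bis(iminium) dichloride 24 (not isolated)
Conditions: POCl3 (3 equiv), DMF (6 equiv), EtOAc, premixed at 0 °C, then 23, -10 °C to rt; then H2O-THF, rt
Reagents that add atoms: N,N-dimethylformamide, CN(C)C=O; water, O
Why: In the Vilsmeier-Haack formylation the chloroiminium ion attacks the only two free, strongly activated ring CH positions of the phloroglucinol much faster at low temperature than it attacks the enolisable cyclopentanone, so no regiochemical choice arises, and the aqueous acid formed on quenching hydrolyses both iminium groups and the dioxolane without touching the stereocentres (C2 is already the thermodynamic epimer).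

## Compound list

1 | (+)-2-carene, (1S,6R)-3,7,7-trimethylbicyclo[4.1.0]hept-2-ene | CC1=C[C@H]2[C@@H](CC1)C2(C)C | starting material
2 | secondary ozonide (1,2,4-trioxolane) of 1, configuration at the two acetal carbons not defined | CC12CC[C@@H]3[C@H](C(O1)OO2)C3(C)C | intermediate
3 | (1S,3R)-2,2-dimethyl-3-(3-oxobutyl)cyclopropane-1-carbaldehyde (cis) | CC(=O)CC[C@@H]1[C@H](C=O)C1(C)C | intermediate
4 | iodoform | IC(I)I | starting material
5 | 4-{(1R,3R)-3-[(E)-2-iodoethenyl]-2,2-dimethylcyclopropyl}butan-2-one | CC(=O)CC[C@@H]1[C@H](/C=C/I)C1(C)C | intermediate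
6 | 2-(2-{(1R,3R)-3-[(E)-2-iodoethenyl]-2,2-dimethylcyclopropyl}ethyl)-2-methyl-1,3-dioxolane | CC1(CC[C@@H]2[C@H](/C=C/I)C2(C)C)OCCO1 | intermediate
7 | 2,4,6-trihydroxybenzaldehyde | O=Cc1c(O)cc(O)cc1O | starting material
8 | 2,4-bis(benzyloxy)-6-hydroxybenzaldehyde | O=Cc1c(O)cc(OCc2ccccc2)cc1OCc1ccccc1 | intermediate
9 | isobutylmagnesium bromide | CC(C)C[Mg]Br | starting material
10 | rac-3,5-bis(benzyloxy)-2-(1-hydroxy-3-methylbutyl)phenol | CC(C)CC(O)c1c(O)cc(OCc2ccccc2)cc1OCc1ccccc1 | intermediate
11 | but-2-yn-1-ol | CC#CCO | starting material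
12 | (but-2-yn-1-yloxy)(tert-butyl)dimethylsilane | CC#CCO[Si](C)(C)C(C)(C)C | intermediate
13 | (Z)-alkenyl pinacol boronate, boron on the CH3-bearing carbon and cis to the vinyl H | C/C(B1OC(C)(C)C(C)(C)O1)=C\CO[Si](C)(C)C(C)(C)C | intermediate
14 | (Z)-{4-[(tert-butyldimethylsilyl)oxy]but-2-en-2-yl}boronic acid | C/C(B(O)O)=C\CO[Si](C)(C)C(C)(C)C | intermediate
15 | diethyl (Z)-{4-[(tert-butyldimethylsilyl)oxy]but-2-en-2-yl}boronate | C/C(B(OCC)OCC)=C\CO[Si](C)(C)C(C)(C)C | intermediate
16 | 3,5-bis(benzyloxy)-6-(3-methylbutylidene)cyclohexa-2,4-dien-1-one, alkyl group drawn toward the carbonyl oxygen and away from the flanking benzyloxy group | CC(C)C/C=C1\C(=O)C=C(OCc2ccccc2)C=C1OCc1ccccc1 | intermediate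
17 | 3,5-bis(benzyloxy)-2-[(2E,4R)-1-(tert-butyldimethylsilyloxy)-3,6-dimethylhept-2-en-4-yl]phenol | CC(C)(C)[Si](C)(C)OC/C=C(\C)[C@@H](CC(C)C)c1c(O)cc(OCc2ccccc2)cc1OCc1ccccc1 | intermediate
18 | tert-butyl({(2E,4R)-3,6-dimethyl-4-[2,4,6-tris(benzyloxy)phenyl]hept-2-en-1-yl}oxy)dimethylsilane | CC(C)(C)[Si](C)(C)OC/C=C(\C)[C@@H](CC(C)C)c1c(OCc2ccccc2)cc(OCc2ccccc2)cc1OCc1ccccc1 | intermediate
19 | (2E,4R)-3,6-dimethyl-4-[2,4,6-tris(benzyloxy)phenyl]hept-2-en-1-ol | OC/C=C(\C)[C@@H](CC(C)C)c1c(OCc2ccccc2)cc(OCc2ccccc2)cc1OCc1ccccc1 | intermediate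
20 | allyl vinyl ether, E enol ether on the (1R,3R)-cyclopropane, E allyl unit, R benzylic carbon | CC1(CC[C@@H]2[C@H](/C=C/OC/C=C(\C)[C@@H](CC(C)C)c3c(OCc4ccccc4)cc(OCc4ccccc4)cc3OCc3ccccc3)C2(C)C)OCCO1 | intermediate
21 | (2R,3R)-2-cyclopropyl-3-methyl-3-[(1R)-arylalkyl]pent-4-enal (full name in step 13) | CC1(CC[C@@H]2[C@H]([C@@H](C=O)[C@](C)(C=C)[C@@H](CC(C)C)c3c(OCc4ccccc4)cc(OCc4ccccc4)cc3OCc3ccccc3)C2(C)C)OCCO1 | intermediate
22 | (2R,3R)-cyclopentanone, aryl as tris(benzyl ether), side chain as dioxolane (full name in step 14) | CC1(CC[C@@H]2[C@H]([C@H]3C(=O)CC[C@]3(C)[C@@H](CC(C)C)c3c(OCc4ccccc4)cc(OCc4ccccc4)cc3OCc3ccccc3)C2(C)C)OCCO1 | intermediate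
23 | alkylphloroglucinol, side chain as dioxolane (full name in step 15) | CC1(CC[C@@H]2[C@H]([C@H]3C(=O)CC[C@]3(C)[C@@H](CC(C)C)c3c(O)cc(O)cc3O)C2(C)C)OCCO1 | intermediate
24 | bis(dimethyliminiomethyl)phloroglucinol dichloride, dioxolane still in place | CC1(CC[C@@H]2[C@H]([C@H]3C(=O)CC[C@]3(C)[C@@H](CC(C)C)c3c(O)c(C=[N+](C)C)c(O)c(C=[N+](C)C)c3O)C2(C)C)OCCO1.[Cl-].[Cl-] | intermediate
25 | CNP0217082.3 (full name in step 16) | CC(=O)CC[C@@H]1[C@H]([C@H]2C(=O)CC[C@]2(C)[C@@H](CC(C)C)c2c(O)c(C=O)c(O)c(C=O)c2O)C1(C)C | target

## Step count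

Total step count: 16.
Longest linear sequence: 11 steps (11 to 25, steps 6 to 16).

## Steps most likely to fail

**Step 10.**
- What may go wrong: the alkyl-substituted quinone methide may tautomerise to the styrene by a 1,5-hydrogen shift, or dimerise, before it is trapped. Alkenyl transfer from an achiral cyclic boronate of 10 may also erode the enantioselectivity.
- Fallback: it sets out from 8 and 14 and comes back at 17. The same quinone methide is generated anionically at low temperature, trapped with a Grignard reagent, and the product is resolved.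
- Aldehyde 8 is acylated (Boc2O, iPr2NEt, cat. DMAP, CH2Cl2) to the aryl tert-butyl carbonate F1.
- Boronic acid 14 undergoes stereoretentive iododeboronation (N-iodosuccinimide, MeCN) to the E-alkenyl iodide F2. Iodine-magnesium exchange (iPrMgCl·LiCl, THF) then converts it into the alkenylmagnesium chloride F3.
- One equivalent of 9 is added to F1 at -78 °C, followed by F3. On warming, the magnesium alkoxide takes over the Boc group, tert-butyl carbonate leaves, and 16 is captured at once to give the racemic phenol F4.
- Preparative chromatography on a chiral stationary phase gives the R enantiomer, which is 17.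

**Step 13.**
- What may go wrong: C-O coupling of two hindered partners may be slow, and facial discrimination at C3 may be insufficient at 120 °C. The latter could include a mismatch with the facial bias of the chiral cyclopropyl group. Thermal opening of the cyclopropane by the homodienyl hydrogen shift may begin on prolonged heating.
- Fallback: it sets out from 6 and 19 and comes back at 21. The same C2-C3 bond is made by an Ireland-Claisen rearrangement near room temperature.
- Compound 6 is borylated (B2pin2, PdCl2(PPh3)2, PPh3, KOPh, toluene, 50 °C) to the E-alkenyl pinacol boronate F5.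
- F5 is oxidised (NaBO3·4H2O, THF-H2O) to the cyclopropylacetaldehyde F6, and further (NaClO2, NaH2PO4, 2-methylbut-2-ene) to the cyclopropylacetic acid F7.
- Esterification with 19 (EDC·HCl, DMAP, CH2Cl2) gives the allyl ester F8.
- LDA and Me3SiCl in THF-DMPU at -78 °C give the Z silyl ketene acetal F9, which should rearrange between rt and 60 °C to the trimethylsilyl ester F10.
- LiAlH4 reduces the crude ester to the primary alcohol F11, and Dess-Martin periodinane oxidises it to 21.

**Step 14.**
- What may go wrong: the crowded acyl rhodium hydride may decarbonylate, and the CO released may poison the catalyst, so that ring closure stalls.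
- Fallback: it sets out from 21 and comes back at 23. The ring is closed by olefin metathesis instead of C-H activation.
- Vinylmagnesium bromide (THF, -78 °C) adds to 21 to give the dienol F12 as a carbinol epimer mixture.
- The second-generation Grubbs catalyst (CH2Cl2, 40 °C) closes the cyclopentenol F13; the new vinyl CH takes the place of C5.
- Dess-Martin periodinane gives the cyclopentenone F14, which can be equilibrated at C2 with DBU if needed.
- The conditions of step 15 (H2, Pd/C) then saturate the enone C=C and remove the three benzyl groups in one operation to give 23.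

## Further compounds

F1 | step 10 | 2,4-bis(benzyloxy)-6-[(tert-butoxycarbonyl)oxy]benzaldehyde | O=Cc1c(OC(=O)OC(C)(C)C)cc(OCc2ccccc2)cc1OCc1ccccc1
F2 | step 10 | (E)-tert-butyl[(3-iodobut-2-en-1-yl)oxy]dimethylsilane | C/C(I)=C\CO[Si](C)(C)C(C)(C)C
F3 | step 10 | {4-[(tert-butyldimethylsilyl)oxy]but-2-en-2-yl}magnesium chloride, magnesium cis to the vinyl H | C/C([Mg]Cl)=C\CO[Si](C)(C)C(C)(C)C
F4 | step 10 | racemic 3,5-bis(benzyloxy)-2-[(2E)-1-(tert-butyldimethylsilyloxy)-3,6-dimethylhept-2-en-4-yl]phenol | CC(C)(C)[Si](C)(C)OC/C=C(\C)C(CC(C)C)c1c(O)cc(OCc2ccccc2)cc1OCc1ccccc1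
F5 | step 13 | E-alkenyl pinacol boronate on the (1R,3S)-cyclopropane, dioxolane side chain | CC1(CC[C@@H]2[C@H](/C=C/B3OC(C)(C)C(C)(C)O3)C2(C)C)OCCO1
F6 | step 13 | cis-{2,2-dimethyl-3-[2-(2-methyl-1,3-dioxolan-2-yl)ethyl]cyclopropyl}acetaldehyde | CC1(CC[C@@H]2[C@H](CC=O)C2(C)C)OCCO1
F7 | step 13 | cis-{2,2-dimethyl-3-[2-(2-methyl-1,3-dioxolan-2-yl)ethyl]cyclopropyl}acetic acid | CC1(CC[C@@H]2[C@H](CC(=O)O)C2(C)C)OCCO1
F8 | step 13 | ester of F7 with allylic alcohol 19 | CC1(CC[C@@H]2[C@H](CC(=O)OC/C=C(\C)[C@@H](CC(C)C)c3c(OCc4ccccc4)cc(OCc4ccccc4)cc3OCc3ccccc3)C2(C)C)OCCO1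
F9 | step 13 | Z trimethylsilyl ketene acetal of F8, cyclopropyl cis to OSiMe3 | CC1(CC[C@@H]2[C@H](/C=C(\O[Si](C)(C)C)OC/C=C(\C)[C@@H](CC(C)C)c3c(OCc4ccccc4)cc(OCc4ccccc4)cc3OCc3ccccc3)C2(C)C)OCCO1
F10 | step 13 | trimethylsilyl (2R,3R)-pent-4-enoate corresponding to 21 | CC1(CC[C@@H]2[C@H]([C@@H](C(=O)O[Si](C)(C)C)[C@](C)(C=C)[C@@H](CC(C)C)c3c(OCc4ccccc4)cc(OCc4ccccc4)cc3OCc3ccccc3)C2(C)C)OCCO1
F11 | step 13 | pent-4-en-1-ol corresponding to 21 | CC1(CC[C@@H]2[C@H]([C@@H](CO)[C@](C)(C=C)[C@@H](CC(C)C)c3c(OCc4ccccc4)cc(OCc4ccccc4)cc3OCc3ccccc3)C2(C)C)OCCO1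
F12 | step 14 | hepta-1,6-dien-3-ol from 21 and vinylmagnesium bromide, carbinol carbon undefined | CC1(CC[C@@H]2[C@H]([C@@H](C(O)C=C)[C@](C)(C=C)[C@@H](CC(C)C)c3c(OCc4ccccc4)cc(OCc4ccccc4)cc3OCc3ccccc3)C2(C)C)OCCO1
F13 | step 14 | cyclopent-2-en-1-ol, carbinol carbon undefined | CC1(CC[C@@H]2[C@H]([C@H]3C(O)C=C[C@]3(C)[C@@H](CC(C)C)c3c(OCc4ccccc4)cc(OCc4ccccc4)cc3OCc3ccccc3)C2(C)C)OCCO1
F14 | step 14 | cyclopent-2-en-1-one | CC1(CC[C@@H]2[C@H]([C@H]3C(=O)C=C[C@]3(C)[C@@H](CC(C)C)c3c(OCc4ccccc4)cc(OCc4ccccc4)cc3OCc3ccccc3)C2(C)C)OCCO1
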